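The route rests on cutting the O1–C2 ether bond of ring C. The 4'-OH of ring B stands para to C2, so this bond is the adduct of the ring A phenol oxygen and a p-quinone methide. C4–C3–C2–ring B is the tyrosine skeleton, with C3 as its alpha carbon. In one operation the key step dehydrogenates the benzylic CH2 of an open chain, closes ring C through O1–C2 and sets C2 under the control of C3. Its precursor is an (R)-alpha-acetoxy dihydrochalcone with free 6'-OH and 4-OH and benzyl ethers on the two other ring A oxygens. It is built from D-tyrosine and an aryllithium derived from methyl 4-O-methylgallate.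

Key step: step 15

Remark: open-chain compounds carry chalcone numbering (primed positions on ring A, C-alpha next to the carbonyl). Compounds 23 and 24 carry flavanone numbering. The target SMILES reads as the trans (2R,3R) isomer.

Step 1
Reactants: 1 D-tyrosine
Product: 4 (R)-2-hydroxy-3-(4-hydroxyphenyl)propanoic acid, via diazonium carboxylate 2 (not isolated), via alpha-lactone 3 (not isolated)
Conditions: NaNO2 (slow addition), 1 M H2SO4, H2O, 0 °C → rt
Reagents that add atoms: water, O
Why: Diazotisation of an alpha-amino acid, in which the carboxylate expels N2 from 2 with inversion to give alpha-lactone 3 and water opens it with a second inversion, so C–O replaces C–N with net retention and the centre stays (R), while cold dilute acid and slow nitrite addition hold back nitrosation of the phenol ring.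

Step 2
Reactants: 4 (R)-2-hydroxy-3-(4-hydroxyphenyl)propanoic acid
Product: 5 (R)-2-hydroxy-3-(4-hydroxyphenyl)-N-methoxy-N-methylpropanamide
Conditions: MeNHOMe·HCl, EDC·HCl, HOBt, N-methylmorpholine, CH2Cl2–DMF, 0 °C → rt
Reagents that add atoms: N,O-dimethylhydroxylamine hydrochloride, CNOC.Cl
Why: Carbodiimide-mediated amide coupling (Weinreb amide formation), in which the amine is far more nucleophilic than the free alcohol and phenol and an alpha-hydroxy acid has no oxazolone pathway for racemisation.

Step 3
Reactants: 5 (R)-2-hydroxy-3-(4-hydroxyphenyl)-N-methoxy-N-methylpropanamide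
Product: 6 (R)-2-hydroxy-N-methoxy-3-[4-(methoxymethoxy)phenyl]-N-methylpropanamide
Conditions: MOMCl (1.1 equiv), K2CO3, acetone, 0 °C → rt
Reagents that add atoms: chloromethyl methyl ether, COCCl
Why: Williamson-type O-alkylation in which carbonate deprotonates only the phenol, so the secondary alcohol stays free and the stereocentre is not touched.

Step 4
Reactants: 6 (R)-2-hydroxy-N-methoxy-3-[4-(methoxymethoxy)phenyl]-N-methylpropanamide
Product: 7 (R)-2-(tert-butyldimethylsilyloxy)-N-methoxy-3-[4-(methoxymethoxy)phenyl]-N-methylpropanamide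
Conditions: TBSCl, imidazole, DMF, rt
Reagents that add atoms: tert-butyldimethylsilyl chloride, CC(C)(C)[Si](C)(C)Cl
Why: Imidazole-promoted silylation of a secondary alcohol, which makes an O–Si bond only and gives a group that withstands an aryllithium and shields the C-alpha proton.

Step 5
Reactants: 8 methyl 3,5-dihydroxy-4-methoxybenzoate
Product: 9 methyl 3,5-bis(benzyloxy)-4-methoxybenzoate
Conditions: BnBr (2.3 equiv), K2CO3, DMF, 60 °C
Reagents that add atoms: benzyl bromide, BrCc1ccccc1
Why: Williamson ether synthesis on two equivalent phenols, with the methyl ester and methyl ether inert to carbonate.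

Step 6
Reactants: 9 methyl 3,5-bis(benzyloxy)-4-methoxybenzoate
Product: 10 [3,5-bis(benzyloxy)-4-methoxyphenyl]methanol
Conditions: LiAlH4, THF, 0 °C → rt; aqueous NaOH work-up
Reagents that add atoms: none
Why: Hydride reduction of an aromatic ester to the benzylic alcohol, to which aryl benzyl and methyl ethers are inert.

Step 7
Reactants: 10 [3,5-bis(benzyloxy)-4-methoxyphenyl]methanol
Product: 11 3,5-bis(benzyloxy)-4-methoxybenzaldehyde
Conditions: activated MnO2, CH2Cl2, rt
Reagents that add atoms: none
Why: Heterogeneous MnO2 oxidation is selective for benzylic alcohols and stops cleanly at the aldehyde.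

Step 8
Reactants: 11 3,5-bis(benzyloxy)-4-methoxybenzaldehyde
Product: 13 3,5-bis(benzyloxy)-4-methoxyphenol, via aryl formate 12 (not isolated)
Conditions: mCPBA, CH2Cl2, 0 °C → rt; aq NaHCO3 wash; crude in MeOH, K2CO3 (cat.), rt
Reagents that add atoms: 3-chloroperoxybenzoic acid, O=C(OO)c1cccc(Cl)c1
Why: Baeyer–Villiger (Dakin-type) oxidation in which the trialkoxy-substituted aryl group migrates to oxygen in preference to hydrogen, and the resulting formate 12 is methanolysed under mild catalysis.

Step 9
Reactants: 13 3,5-bis(benzyloxy)-4-methoxyphenol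
Product: 14 1,3-bis(benzyloxy)-2-methoxy-5-(methoxymethoxy)benzene
Conditions: MOMCl, i-Pr2NEt, CH2Cl2, 0 °C → rt
Reagents that add atoms: chloromethyl methyl ether, COCCl
Why: O-alkylation of the phenol before halogenation masks the hydroquinone monoether motif, so the brominating agent of the next step cannot oxidise the ring to a quinone.

Step 10
Reactants: 14 1,3-bis(benzyloxy)-2-methoxy-5-(methoxymethoxy)benzene
Product: 15 2,4-bis(benzyloxy)-1-bromo-3-methoxy-6-(methoxymethoxy)benzene
Conditions: NBS (1.0 equiv), MeCN, 0 °C, dark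
Reagents that add atoms: N-bromosuccinimide, O=C1CCC(=O)N1Br
Why: Electrophilic aromatic bromination at one of the two symmetry-equivalent ring C–H positions, each flanked by two oxygens, in which the first bromine deactivates and crowds the ring against a second substitution and the polar solvent and darkness suppress radical benzylic bromination.

Step 11
Reactants: 15 2,4-bis(benzyloxy)-1-bromo-3-methoxy-6-(methoxymethoxy)benzene; 7 (R)-2-(tert-butyldimethylsilyloxy)-N-methoxy-3-[4-(methoxymethoxy)phenyl]-N-methylpropanamide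
Product: 18 (R)-1-[2,4-bis(benzyloxy)-3-methoxy-6-(methoxymethoxy)phenyl]-2-(tert-butyldimethylsilyloxy)-3-[4-(methoxymethoxy)phenyl]propan-1-one, via aryllithium 16 (not isolated), via lithium hemiaminal chelate 17 (not isolated)
Conditions: 15, n-BuLi (1.05 equiv), THF, −78 °C; then 7, −78 → −30 °C; sat. aq NH4Cl
Reagents that add atoms: none
Why: Bromine–lithium exchange outruns any attack on the benzyl or MOM ethers at −78 °C, and aryllithium 16 adds only once because chelate 17 persists until the quench (Weinreb ketone synthesis), while the bulky silyl ether and the low temperature protect the C-alpha proton so that the (R) centre is carried over.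

Step 12
Reactants: 18 (R)-1-[2,4-bis(benzyloxy)-3-methoxy-6-(methoxymethoxy)phenyl]-2-(tert-butyldimethylsilyloxy)-3-[4-(methoxymethoxy)phenyl]propan-1-one
Product: 19 (R)-1-[2,4-bis(benzyloxy)-3-methoxy-6-(methoxymethoxy)phenyl]-2-hydroxy-3-[4-(methoxymethoxy)phenyl]propan-1-one
Conditions: TBAF/AcOH (1:1), THF, 0 °C → rt
Reagents that add atoms: none
Why: Fluoride-driven Si–O cleavage buffered by acetic acid, so the alpha-hydroxy ketone neither epimerises nor undergoes alpha-ketol isomerisation, and MOM and benzyl ethers are untouched.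

Step 13
Reactants: 19 (R)-1-[2,4-bis(benzyloxy)-3-methoxy-6-(methoxymethoxy)phenyl]-2-hydroxy-3-[4-(methoxymethoxy)phenyl]propan-1-one
Product: 20 (R)-1-[2,4-bis(benzyloxy)-3-methoxy-6-(methoxymethoxy)phenyl]-3-[4-(methoxymethoxy)phenyl]-1-oxopropan-2-yl acetate
Conditions: Ac2O, pyridine, DMAP (cat.), CH2Cl2, 0 °C
Reagents that add atoms: acetic anhydride, CC(=O)OC(C)=O
Why: DMAP-catalysed acetylation of the only free hydroxyl, in which the C–O bond at the stereocentre is retained and pyridine is too weak a base to enolise the twisted di-ortho-substituted aryl ketone.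

Step 14
Reactants: 20 (R)-1-[2,4-bis(benzyloxy)-3-methoxy-6-(methoxymethoxy)phenyl]-3-[4-(methoxymethoxy)phenyl]-1-oxopropan-2-yl acetate
Product: 21 (R)-1-[2,4-bis(benzyloxy)-6-hydroxy-3-methoxyphenyl]-3-(4-hydroxyphenyl)-1-oxopropan-2-yl acetate
Conditions: NaHSO4·SiO2, CH2Cl2, rt
Reagents that add atoms: none
Why: Acid-catalysed hydrolysis of the two phenolic acetals on a weakly acidic solid support, where no alcohol is present to transesterify the acetate, the acid is too mild to cleave the benzyl ether next to the ketone, and the absence of base prevents both enolisation at C-alpha and displacement of the acetate by the freed 6'-phenol.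

Step 15
Reactants: 21 (R)-1-[2,4-bis(benzyloxy)-6-hydroxy-3-methoxyphenyl]-3-(4-hydroxyphenyl)-1-oxopropan-2-yl acetate
Product: 23 (2R,3R)-5,7-bis(benzyloxy)-2-(4-hydroxyphenyl)-6-methoxy-4-oxochroman-3-yl acetate, via p-quinone methide 22 (not isolated)
Conditions: DDQ (1.0 equiv, slow addition), 4 Å MS, CH2Cl2, −20 °C → rt
Reagents that add atoms: none
Why: Proposed new method: DDQ formally takes a hydride from the benzylic CH2 and the proton of the para 4-OH of ring B to give p-quinone methide 22, whose exocyclic carbon is attacked by the ketone-chelated 6'-OH in an intramolecular oxa-1,6-conjugate addition that re-aromatises ring B and forms O1–C2. The closest known reaction types are the DDQ cyclodehydrogenation of 2'-hydroxydihydrochalcones to flavanones and the DDQ-induced cycloetherification of 4-hydroxyphenyl alkanols through p-quinone methides, neither of which has been run on an alpha-acyloxy dihydrochalcone with 1,2-induction. Ring C closes in the 6-exo-trig mode, because of the C2=C1' double bond only C2 becomes a member of the new ring. C2 is controlled by the C3 stereocentre: allylic 1,3-strain puts H-3 in the plane of the quinone methide, C4 with its tethered phenol on one face and the acetoxy group anti to the incoming oxygen, which is a chair-like transition state with aryl and acetoxy equatorial leading to the trans (2R,3R) product, and any cis isomer can drain to trans by reversible opening at C2 without touching C3. Chemoselectivity for ring B over ring A, whose 6'-OH lies para to the 3'-OMe, relies on the acyl group and the strong OH to C=O hydrogen bond that make ring A harder to oxidise and on the exclusion of water and alcohols, while regioselectivity relies on the 2'-O-benzyl group, which leaves a single phenol able to close and so gives the 6-methoxy and not the 8-methoxy pattern. A single equivalent of oxidant, the low starting temperature, the absence of base and the pre-organised nucleophile should let closure win over proton loss from C3 of 22 (which would give the achiral alpha-acetoxychalcone) and over further dehydrogenation to the flavonol.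

Step 16
Reactants: 23 (2R,3R)-5,7-bis(benzyloxy)-2-(4-hydroxyphenyl)-6-methoxy-4-oxochroman-3-yl acetate
Product: 24 6-methoxyaromadendrin 3-O-acetate
Conditions: H2 (1 atm), 10% Pd/C, EtOAc, rt
Reagents that add atoms: none
Why: Catalytic hydrogenolysis of the two aryl benzyl ethers in a neutral aprotic medium at atmospheric pressure, which should spare the acetate, the ketone and the endocyclic C2–O1 bond and therefore both stereocentres.

Compound list
1 | D-tyrosine | N[C@H](Cc1ccc(O)cc1)C(=O)O | starting material
2 | (R)-1-carboxylato-2-(4-hydroxyphenyl)ethanediazonium (diazonium carboxylate) | N#[N+][C@H](Cc1ccc(O)cc1)C(=O)[O-] | intermediate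
3 | (S)-3-(4-hydroxybenzyl)oxiran-2-one (alpha-lactone) | O1[C@@H](Cc2ccc(O)cc2)C1=O | intermediate
4 | (R)-2-hydroxy-3-(4-hydroxyphenyl)propanoic acid | O[C@H](Cc1ccc(O)cc1)C(=O)O | intermediate
5 | (R)-2-hydroxy-3-(4-hydroxyphenyl)-N-methoxy-N-methylpropanamide | O[C@H](Cc1ccc(O)cc1)C(=O)N(C)OC | intermediate
6 | (R)-2-hydroxy-N-methoxy-3-[4-(methoxymethoxy)phenyl]-N-methylpropanamide | O[C@H](Cc1ccc(OCOC)cc1)C(=O)N(C)OC | intermediate
7 | (R)-2-(tert-butyldimethylsilyloxy)-N-methoxy-3-[4-(methoxymethoxy)phenyl]-N-methylpropanamide | CC(C)(C)[Si](C)(C)O[C@H](Cc1ccc(OCOC)cc1)C(=O)N(C)OC | intermediate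
8 | methyl 3,5-dihydroxy-4-methoxybenzoate | COC(=O)c1cc(O)c(OC)c(O)c1 | starting material
9 | methyl 3,5-bis(benzyloxy)-4-methoxybenzoate | COC(=O)c1cc(OCc2ccccc2)c(OC)c(OCc2ccccc2)c1 | intermediate
10 | [3,5-bis(benzyloxy)-4-methoxyphenyl]methanol | OCc1cc(OCc2ccccc2)c(OC)c(OCc2ccccc2)c1 | intermediate
11 | 3,5-bis(benzyloxy)-4-methoxybenzaldehyde | O=Cc1cc(OCc2ccccc2)c(OC)c(OCc2ccccc2)c1 | intermediate
12 | 3,5-bis(benzyloxy)-4-methoxyphenyl formate | O=COc1cc(OCc2ccccc2)c(OC)c(OCc2ccccc2)c1 | intermediate
13 | 3,5-bis(benzyloxy)-4-methoxyphenol | COc1c(OCc2ccccc2)cc(O)cc1OCc1ccccc1 | intermediate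
14 | 1,3-bis(benzyloxy)-2-methoxy-5-(methoxymethoxy)benzene | COCOc1cc(OCc2ccccc2)c(OC)c(OCc2ccccc2)c1 | intermediate
15 | 2,4-bis(benzyloxy)-1-bromo-3-methoxy-6-(methoxymethoxy)benzene | COCOc1cc(OCc2ccccc2)c(OC)c(OCc2ccccc2)c1Br | intermediate
16 | [2,4-bis(benzyloxy)-3-methoxy-6-(methoxymethoxy)phenyl]lithium | COCOc1cc(OCc2ccccc2)c(OC)c(OCc2ccccc2)c1[Li] | intermediate
17 | lithium alkoxide of the tetrahedral N-methoxy-N-methyl hemiaminal (C2 R, C1 not assigned) | COCOc1cc(OCc2ccccc2)c(OC)c(OCc2ccccc2)c1C(O[Li])(N(C)OC)[C@H](O[Si](C)(C)C(C)(C)C)Cc1ccc(OCOC)cc1 | intermediate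
18 | (R)-1-[2,4-bis(benzyloxy)-3-methoxy-6-(methoxymethoxy)phenyl]-2-(tert-butyldimethylsilyloxy)-3-[4-(methoxymethoxy)phenyl]propan-1-one | COCOc1cc(OCc2ccccc2)c(OC)c(OCc2ccccc2)c1C(=O)[C@H](O[Si](C)(C)C(C)(C)C)Cc1ccc(OCOC)cc1 | intermediate
19 | (R)-1-[2,4-bis(benzyloxy)-3-methoxy-6-(methoxymethoxy)phenyl]-2-hydroxy-3-[4-(methoxymethoxy)phenyl]propan-1-one | COCOc1cc(OCc2ccccc2)c(OC)c(OCc2ccccc2)c1C(=O)[C@H](O)Cc1ccc(OCOC)cc1 | intermediate
20 | (R)-1-[2,4-bis(benzyloxy)-3-methoxy-6-(methoxymethoxy)phenyl]-3-[4-(methoxymethoxy)phenyl]-1-oxopropan-2-yl acetate | COCOc1cc(OCc2ccccc2)c(OC)c(OCc2ccccc2)c1C(=O)[C@H](OC(C)=O)Cc1ccc(OCOC)cc1 | intermediate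
21 | (R)-1-[2,4-bis(benzyloxy)-6-hydroxy-3-methoxyphenyl]-3-(4-hydroxyphenyl)-1-oxopropan-2-yl acetate | COc1c(OCc2ccccc2)cc(O)c(C(=O)[C@H](OC(C)=O)Cc2ccc(O)cc2)c1OCc1ccccc1 | intermediate
22 | (R)-1-[2,4-bis(benzyloxy)-6-hydroxy-3-methoxyphenyl]-1-oxo-3-(4-oxocyclohexa-2,5-dien-1-ylidene)propan-2-yl acetate (p-quinone methide) | COc1c(OCc2ccccc2)cc(O)c(C(=O)[C@H](OC(C)=O)C=C2C=CC(=O)C=C2)c1OCc1ccccc1 | intermediate
23 | (2R,3R)-5,7-bis(benzyloxy)-2-(4-hydroxyphenyl)-6-methoxy-4-oxochroman-3-yl acetate | COc1c(OCc2ccccc2)cc2c(c1OCc1ccccc1)C(=O)[C@H](OC(C)=O)[C@@H](c1ccc(O)cc1)O2 | intermediate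
24 | 6-methoxyaromadendrin 3-O-acetate, (2R,3R)-5,7-dihydroxy-2-(4-hydroxyphenyl)-6-methoxy-4-oxochroman-3-yl acetate | COc1c(O)cc2c(c1O)C(=O)[C@H](OC(C)=O)[C@@H](c1ccc(O)cc1)O2 | target

Total step count: 16.
Longest linear sequence: 12 steps (8 to 24, steps 5–16). The tyrosine branch contributes steps 1–4.

Steps most likely to fail

1. Step 15.
- **Risk:** The oxidant may attack the electron-rich ring A instead of ring B. The quinone methide may lose the C3 proton before it is trapped, which would erode enantiopurity. The product may also be dehydrogenated further.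
- **Fallback:** This uses known chemistry and makes O1–C2 by epoxide opening instead of C–H oxidation. It sets out from bromide 15 and returns at target 24. Bromine–lithium exchange of 15 to aryllithium 16 and acylation with N-methoxy-N-methylacetamide should give the 2'-MOM-protected acetophenone F1. Claisen–Schmidt condensation with 4-(benzyloxy)benzaldehyde (KOH, EtOH) should give the (E)-chalcone F2. Juliá–Colonna epoxidation (poly-L-leucine, urea–H2O2, DBU, THF) should give the (alphaR,betaS)-epoxychalcone F3. HCl in MeOH–THF strips the MOM group, and the freed phenol opens the oxirane at its benzylic carbon while the C-alpha–O bond is kept, giving the trans-(2R,3R)-tri-O-benzyl flavanonol F4. Ac2O–pyridine acetylates its only hydroxyl to the flavanonol 3-O-acetate F5. Hydrogenolysis of the three benzyl ethers (H2, Pd/C, EtOAc) then delivers 24.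

2. Step 11.
- **Risk:** Addition of the di-ortho-substituted aryllithium to the branched amide may be sluggish. That would leave room for deprotonation at C-alpha, with loss of configuration, or for base-induced breakdown of the N-methoxy amide.
- **Fallback:** A smaller and more electrophilic carbonyl partner is used, and the oxidation level is adjusted afterwards. It sets out from amide 7 (with bromide 15) and returns at ketone 18. DIBAL-H (THF, −78 °C) reduces 7 to the alpha-silyloxy aldehyde F6, which is used at once. Aryllithium 16, made from 15 as before, adds to it at −78 °C to give the benzylic carbinol F7 as a mixture of epimers at the new, transient centre. Dess–Martin periodinane (NaHCO3, CH2Cl2) oxidises both epimers to 18.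

3. Step 14.
- **Risk:** Unmasking the two phenols may be accompanied by loss of the acetate or by cleavage of the carbonyl-activated benzyl ether next to the ketone. The liberated formaldehyde equivalent may also alkylate ring A.
- **Fallback:** Acid and acetate never meet. It sets out from alpha-hydroxy ketone 19 and returns at 21. HCl in MeOH (40 °C) removes both MOM groups from 19 to give the alpha-hydroxy dihydrochalcone triol F8. Ac2O–pyridine converts it into the triacetate F9. The two aryl acetates are then cleaved chemoselectively under neutral conditions (NH4OAc, aqueous MeOH, rt), which leave the secondary alkyl acetate in place and give 21.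

Further compounds
F1 | step 15 | 1-[2,4-bis(benzyloxy)-3-methoxy-6-(methoxymethoxy)phenyl]ethan-1-one | COCOc1cc(OCc2ccccc2)c(OC)c(OCc2ccccc2)c1C(C)=O
F2 | step 15 | (E)-1-[2,4-bis(benzyloxy)-3-methoxy-6-(methoxymethoxy)phenyl]-3-[4-(benzyloxy)phenyl]prop-2-en-1-one | COCOc1cc(OCc2ccccc2)c(OC)c(OCc2ccccc2)c1C(=O)/C=C/c1ccc(OCc2ccccc2)cc1
F3 | step 15 | [2,4-bis(benzyloxy)-3-methoxy-6-(methoxymethoxy)phenyl]{(2R,3S)-3-[4-(benzyloxy)phenyl]oxiran-2-yl}methanone | COCOc1cc(OCc2ccccc2)c(OC)c(OCc2ccccc2)c1C(=O)[C@@H]1O[C@H]1c1ccc(OCc2ccccc2)cc1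
F4 | step 15 | (2R,3R)-5,7-bis(benzyloxy)-2-[4-(benzyloxy)phenyl]-3-hydroxy-6-methoxychroman-4-one | COc1c(OCc2ccccc2)cc2c(c1OCc1ccccc1)C(=O)[C@H](O)[C@@H](c1ccc(OCc3ccccc3)cc1)O2
F5 | step 15 | (2R,3R)-5,7-bis(benzyloxy)-2-[4-(benzyloxy)phenyl]-6-methoxy-4-oxochroman-3-yl acetate | COc1c(OCc2ccccc2)cc2c(c1OCc1ccccc1)C(=O)[C@H](OC(C)=O)[C@@H](c1ccc(OCc3ccccc3)cc1)O2
F6 | step 11 | (R)-2-(tert-butyldimethylsilyloxy)-3-[4-(methoxymethoxy)phenyl]propanal | CC(C)(C)[Si](C)(C)O[C@H](Cc1ccc(OCOC)cc1)C=O
F7 | step 11 | (2R)-1-[2,4-bis(benzyloxy)-3-methoxy-6-(methoxymethoxy)phenyl]-2-(tert-butyldimethylsilyloxy)-3-[4-(methoxymethoxy)phenyl]propan-1-ol (both C1 epimers) | COCOc1cc(OCc2ccccc2)c(OC)c(OCc2ccccc2)c1C(O)[C@H](O[Si](C)(C)C(C)(C)C)Cc1ccc(OCOC)cc1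
F8 | step 14 | (R)-1-[2,4-bis(benzyloxy)-6-hydroxy-3-methoxyphenyl]-2-hydroxy-3-(4-hydroxyphenyl)propan-1-one | COc1c(OCc2ccccc2)cc(O)c(C(=O)[C@H](O)Cc2ccc(O)cc2)c1OCc1ccccc1
F9 | step 14 | (R)-1-[6-acetoxy-2,4-bis(benzyloxy)-3-methoxyphenyl]-3-(4-acetoxyphenyl)-1-oxopropan-2-yl acetate | COc1c(OCc2ccccc2)cc(OC(C)=O)c(C(=O)[C@H](OC(C)=O)Cc2ccc(OC(C)=O)cc2)c1OCc1ccccc1
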